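## Analysis of the target

The target is a labdane ester: a trans-decalin (ring A: C1–C5 and C10; ring B: C5–C10) with the C18 methyl and the C19 acyloxymethyl group on C4, the C17 methyl and a hydroxyl group on C8, the C20 methyl on C10, and on C9 the chain C11–C12–C13(=C16)–C14=C15 (labdane numbering, used throughout). All five stereocenters lie in the ring system and are contiguous along C4–C5–C10–C9–C8, (4S,5R,8R,9R,10S): 5α-H and 10β-CH3 (trans fusion), 9α-H with the chain equatorial, 8α-OH equatorial with C17 axial, and at C4 the oxidized carbon C19 axial (β), 1,3-diaxial to C20. C4 and C10 are quaternary and C8 is a tertiary carbinol, so three of the five centers cannot be corrected later by epimerization. The hard point is C4: its two one-carbon substituents differ only in oxidation level, the oxidized one sits in the more hindered axial position, and ring A (C1–C3 bare methylenes) offers no functional group from which to reach it. The sensitive groups all lie outside the rings: the 2-substituted buta-1,3-diene (acids, radicals, electrophiles), the Z-enoate (light, bases, nucleophiles and metal hydrides give the E isomer), the free phenol, and the tertiary alcohol (dehydration, ether formation with the chain). They therefore enter late, in the order C8–OH, diene, Z-enoate, and the ring system with its C4 problem is what the strategy must solve.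

## Retrosynthetic reasoning

The Z-enoate is the most fragile group and is made last. The Cα=Cβ bond of the coumarate is cut (24 ⇒ 23 ⇒ 21 + 22): a Z-selective Still–Gennari olefination builds the alkene on the molecule, so that no preformed Z-cinnamic acid has to survive the slow acylation of the hindered, neopentyl C19 alcohol. The C19–O acyl bond is then cut (21 ⇒ 19 + 20). The forward acylation must tell the primary C19–OH from the tertiary C8–OH, which sterics secure.

The C13–C14 bond is cut next (19 ⇒ 17 ⇒ 15). A 2-substituted buta-1,3-diene is the coupling product of a 1-alken-2-yl triflate with a vinyl metal, and that triflate is the kinetic enol derivative of a methyl ketone. This puts C13 at the ketone level, which is what the cheap C13 building block 1 supplies, and it avoids a dehydration that would give regioisomeric dienes. The forward steps must enolize toward C16 and not C12, and the two hydroxyl groups need a short-lived silyl cover (16).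

Ketone 15 is traced to the bicyclic keto ester 9 by functional group changes only (15 ⇒ 13 ⇒ 12 ⇒ 10 ⇒ 9). The C3 oxygen, which the key step needs and the target lacks, is removed as the secondary partner of a 3,19-diol by radical deoxygenation. One hydride reduction converts the C3 ketone, the C19 ester and a C8 spiro-epoxide together. The C8–O bond comes from face-selective epoxidation of an exocyclic C8=C17 alkene, so C8 is relayed from C10, whose axial methyl group blocks the β-face.

The key disconnection cuts C4–C5 and C9–C10 (9 ⇒ 8), which opens both rings and leaves an acyclic triene. The cut is made there because C4 then becomes the α-carbon of a 2-methyl-3-oxo ester. That carbon can be turned into a radical selectively in the presence of the alkenes, it already carries C18 and C19 at different oxidation levels, and the ester is the natural seat for a chiral auxiliary. A cationic opening of the same bonds was not chosen because an allylic C19 oxygen makes the C3=C4 alkene the least nucleophilic site of the chain, so initiation would not be selective. Forward, the reaction must close two six-membered rings in the endo mode, set C4, C5, C9 and C10, and end in the C8=C17 alkene.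

Triene 8 is cut at C1–C2 (8 ⇒ 7 + 4): γ-alkylation of the dianion of acetoacetate 7 with allylic bromide 4 joins a C5 unit (C2, C3, C4, C18, C19) to a C13 unit. Bromide 4 comes from 1 by ketalization (2), E-selective allylic oxidation of the terminal methyl group (3) and bromination. The E geometry of both alkenes, which later fixes the trans fusion and the equatorial chain, is kept. Ester 7 comes from 5 and 6 by transesterification. The ketal keeps the dianion and, later, the hydride away from C13.

## Alternatives that were turned down

Alternative 1: annulation and relay (the textbook route). Disconnection: the decalin is bought as the Robinson annulation product, (S)-Wieland–Miescher ketone A1, and the stereocenters are added one or two at a time. Forward key step: after ketalization of the saturated ketone, reductive methoxycarbonylation of the enone of A1 and methylation of the β-keto ester from the α-face give keto ester A2 with C4, C5 and C10 in place. Turned down because A2 still lacks the C3 deoxygenation, the C17 methyl group, the C8 oxygen and the whole C9 chain. All of these must be built on one hindered C9 carbonyl next to the quaternary C10, C8 and C9 would be set in separate, weakly controlled steps, and the count passes twenty steps.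

Alternative 2: tricyclization by hydrogen-atom transfer. Disconnection: C4–C5, C9–C10 and C8–O, with no oxygen at C3. Forward key step: a metal-hydride hydrogen-atom transfer to the 1,1-disubstituted alkene of trienone A3 gives the tertiary C4 radical, which after radical–polar crossover cyclizes twice and is captured by the ketone oxygen to give enol ether A4 in one step. Turned down on stereochemical grounds: C4 forms from a planar center carrying CH3 and CH2OSi groups of almost equal size, so nothing decides which becomes axial, and the achiral chain offers no handle for the absolute configuration. A racemic mixture of C4 epimers would cost more to resolve than the three steps the missing C3 oxygen saves.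

Alternative 3: chiral pool and late C–H oxidation. Disconnection: the C19–O bond, cut back to a C–H bond of commercial (+)-sclareolide A5, which already holds C5, C8, C9 and C10. Forward key step: hydroxylation of the axial C19 methyl group to 19-hydroxysclareolide A6, then opening of the lactone toward the side chain. Turned down because the C19–H bonds are primary, hindered by C20 and out of reach of every oxygen in A5, while C–H oxidants on this skeleton prefer the C2 and C3 methylene groups. A directing group would first have to be built at C3 or C6 and then removed, and the equatorial C18 methyl group would compete.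

Key step: step 6

Remark 1 (assumption): the phenyl ring of the (1R,2S,5R)-8-phenylmenthyl ester is taken to cover the face of the C4 radical whose blocking leads to the 4β-ester, 10β-methyl series drawn for 9; if the sense is the opposite, the enantiomeric auxiliary is used and nothing else changes.

Remark 2 (assumption): 1 is used as the pure E isomer, and 20 and 22 are taken as purchasable (each is otherwise one routine step from a commercial ester or phenol).

## Route

Step 1
Reactants: 1 (E)-geranylacetone
Product: 2 2-[(3E)-4,8-dimethylnona-3,7-dien-1-yl]-2-methyl-1,3-dioxolane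
Conditions: ethylene glycol, PPTS (cat.), benzene, reflux, Dean–Stark trap
Reagents that add atoms: ethylene glycol, OCCO
Why: Acid-catalysed ketalization with azeotropic removal of water; the ketone must be masked against the dianion of step 5 and the hydride of step 8, and the trisubstituted alkenes do not react under these weakly acidic conditions.

Step 2
Reactants: 2 geranylacetone ketal
Product: 3 (2E,6E)-2,6-dimethyl-9-(2-methyl-1,3-dioxolan-2-yl)nona-2,6-dien-1-ol
Conditions: SeO2 (cat.), t-BuOOH, CH2Cl2, 0 °C to rt
Reagents that add atoms: tert-butyl hydroperoxide, CC(C)(C)OO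
Why: Selenium dioxide allylic oxidation (ene reaction, then [2,3]-sigmatropic shift) attacks the terminal, least hindered trisubstituted alkene at its E-methyl group, so the new CH2OH is trans to the chain and the E geometry of the future C5=C10 alkene is fixed. The reaction is stopped before over-oxidation to the enal becomes important.

Step 3
Reactants: 3 allylic alcohol
Product: 4 2-[(3E,7E)-9-bromo-4,8-dimethylnona-3,7-dien-1-yl]-2-methyl-1,3-dioxolane
Conditions: CBr4, PPh3, CH2Cl2, −20 to 0 °C
Reagents that add atoms: carbon tetrabromide, BrC(Br)(Br)Br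
Why: Appel bromination under neutral conditions; a primary allylic alcohol reacts by direct substitution without allylic shift or E/Z isomerization, and the ketal survives.

Step 4
Reactants: 5 (−)-8-phenylmenthol; 6 ethyl 2-methyl-3-oxobutanoate
Product: 7 (1R,2S,5R)-8-phenylmenthyl 2-methyl-3-oxobutanoate (both epimers at C2 of the butanoate)
Conditions: DMAP (cat.), toluene, reflux, slow removal of EtOH
Reagents that add atoms: none
Why: DMAP-catalysed transesterification of a β-keto ester, which runs through the acylketene and so also works with a hindered secondary alcohol; the configuration at C2 of the butanoate is of no consequence because this carbon becomes the radical center in step 6.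

Step 5
Reactants: 7 auxiliary acetoacetate; 4 allylic bromide
Product: 8 (1R,2S,5R)-8-phenylmenthyl (6E,10E)-2,6,10-trimethyl-13-(2-methyl-1,3-dioxolan-2-yl)-3-oxotrideca-6,10-dienoate
Conditions: NaH, THF, 0 °C; n-BuLi, 0 °C; then 4, 0 °C to rt
Reagents that add atoms: none
Why: γ-Alkylation of the dianion of a β-keto ester: the more basic terminal carbanion displaces the primary allylic bromide by SN2 substitution, which forms the C1–C2 bond and leaves the alkene geometry untouched.

Step 6
Reactants: 8 triene β-keto ester
Product: 9 (1R,2S,5R)-8-phenylmenthyl 13,13-(ethylenedioxy)-3-oxo-14,15-dinorlabd-8(17)-en-19-oate (4α-CH3, 4β-ester, 5α-H, 9α-H, 10β-CH3)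
Conditions: Mn(OAc)3·2H2O (2.2 equiv), Cu(OAc)2·H2O (1 equiv), degassed EtOH, 25–40 °C
Reagents that add atoms: none
Why: Trivalent manganese oxidizes the enol of the 2-methyl β-keto ester to the electrophilic tertiary C4 radical, which adds to C5 of the C5=C10 alkene; the tertiary C10 radical then adds to C9 of the C8=C9 alkene, and divalent copper (regenerated by trivalent manganese) oxidizes the tertiary C8 radical to the exocyclic C8=C17 alkene by loss of the least hindered β-hydrogen. The closest known reaction type is the manganese triacetate/copper diacetate oxidative polyene cyclization of 2-alkylacetoacetates, which in its arene- and alkene-terminated forms gives the same 3-oxo-4-methyl-4-carboxylate trans-decalin; ethanol, a known solvent for it, replaces acetic acid so that the ketal is not hydrolysed. Both rings close in the 6-endo-trig mode, because the methyl groups on C10 and C8 block the 5-exo positions and make the endo adduct radicals tertiary. C4: this class of radical cyclizes with the ester carbon axial (cis to C20) and the methyl group equatorial, and the face of C4 that bonds to C5 is the one not covered by the phenyl ring of the auxiliary. C5 and C10: a chair transition state on the E-configured C5=C10 alkene gives the trans ring fusion. C9: the second chair on the E-configured C8=C9 alkene places the chain equatorial, cis to C20. The step needs chemoselective oxidation of the β-keto ester in the presence of the ketal and the isolated alkenes, which its far higher enol content secures, and ring closure of the C10 radical faster than its oxidation, which a low stationary concentration of divalent copper favours.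

Step 7
Reactants: 9 bicyclic alkene
Product: 10 (1R,2S,5R)-8-phenylmenthyl 8α,17-epoxy-13,13-(ethylenedioxy)-3-oxo-14,15-dinorlabdan-19-oate
Conditions: m-CPBA, NaHCO3, CH2Cl2, 0 °C
Reagents that add atoms: m-chloroperbenzoic acid, OOC(=O)c1cccc(Cl)c1
Why: Prilezhaev epoxidation of the only 1,1-disubstituted alkene; the axial C20 methyl group, 1,3-diaxial to the β-face of C8, sends the peracid to the α-face, so the oxygen is α (equatorial) and C17 is β at C8. The hindered C3 ketone is not expected to undergo Baeyer–Villiger oxidation at this temperature, and the buffer protects the ketal.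

Step 8
Reactants: 10 epoxy keto ester
Product: 12 3β,8α,19-trihydroxy-14,15-dinorlabdan-13-one, via triol ketal 11 (not isolated)
Conditions: LiAlH4, THF, 0 °C to reflux; then 1 M HCl, THF, rt
Reagents that add atoms: water, O
Why: Hydride does three jobs: it opens the spiro-epoxide at the primary carbon C17 (SN2), which turns C17 into the axial methyl group and leaves the 8α-hydroxyl group; it reduces the C3 ketone from the less hindered α-face to the equatorial 3β-alcohol; and it cleaves the hindered ester to the C19 alcohol with release of 5, which can be recovered. Aqueous acid then removes the ketal; the open hydroxy ketone is in equilibrium with its cyclic hemiketal.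

Step 9
Reactants: 12 triol ketone
Product: 13 8α-hydroxy-3β,19-(thiocarbonyldioxy)-14,15-dinorlabdan-13-one (cyclic thionocarbonate)
Conditions: 1,1'-thiocarbonyldiimidazole, DMAP (cat.), THF, 65 °C
Reagents that add atoms: 1,1'-thiocarbonyldiimidazole, S=C(n1ccnc1)n1ccnc1
Why: The equatorial 3β-hydroxyl and the axial C19 hydroxymethyl group are gauche and close a six-membered cyclic thionocarbonate, whereas the tertiary 8-hydroxyl group does not react with this reagent.

Step 10
Reactants: 13 cyclic thionocarbonate
Product: 15 8α,19-dihydroxy-14,15-dinorlabdan-13-one, via stannyl thiolcarbonate 14 (not isolated)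
Conditions: Bu3SnH, AIBN (cat.), toluene, 110 °C; then NaOH, MeOH/H2O, rt
Reagents that add atoms: none
Why: Barton deoxygenation of a cyclic thionocarbonate: the stannyl radical adds to sulfur and the adduct fragments at the C3–O bond, because this gives the secondary and not the primary radical, so C3 is reduced and C19 keeps its oxygen as a thiolcarbonate that base hydrolyses. The ketone, the tertiary alcohol and the ring stereocenters are not touched by the radical chain.

Step 11
Reactants: 15 diol ketone
Product: 16 8α,19-bis(trimethylsilyloxy)-14,15-dinorlabdan-13-one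
Conditions: N-(trimethylsilyl)imidazole, CH2Cl2, rt to 40 °C
Reagents that add atoms: N-(trimethylsilyl)imidazole, C[Si](C)(C)n1ccnc1
Why: Silylation of both hydroxyl groups, the tertiary one included, with a reagent that does not enolize the ketone; the ethers keep the alkoxides from being sulfonylated and keep the 8-alkoxide from adding to the ketone in step 12.

Step 12
Reactants: 16 bis-silyl ketone
Product: 17 8α,19-bis(trimethylsilyloxy)-14,15-dinorlabd-13(16)-en-13-yl trifluoromethanesulfonate
Conditions: KN(SiMe3)2, THF, −78 °C; then PhNTf2, −78 to 0 °C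
Reagents that add atoms: N-phenylbis(trifluoromethanesulfonimide), O=S(=O)(N(c1ccccc1)S(=O)(=O)C(F)(F)F)C(F)(F)F
Why: Kinetic deprotonation of the methyl ketone by a hindered amide base at low temperature occurs at the methyl group C16, and O-sulfonylation of that enolate gives the 1-alken-2-yl triflate.

Step 13
Reactants: 17 enol triflate
Product: 19 labda-13(16),14-diene-8α,19-diol, via bis-silyl diene 18 (not isolated)
Conditions: tributyl(vinyl)stannane, Pd(PPh3)4 (cat.), LiCl, THF, 65 °C; then K2CO3, MeOH, rt
Reagents that add atoms: tributyl(vinyl)stannane, C=C[Sn](CCCC)(CCCC)CCCC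
Why: Stille coupling of the alkenyl triflate with the vinylstannane at zerovalent palladium forms the C13–C14 bond and with it the 2-substituted 1,3-diene, with no regiochemical question; methanolysis then removes both trimethylsilyl ethers under conditions that leave the diene and the tertiary alcohol alone.

Step 14
Reactants: 19 diene diol; 20 2-[bis(2,2,2-trifluoroethoxy)phosphoryl]acetic acid
Product: 21 8α-hydroxylabda-13(16),14-dien-19-yl 2-[bis(2,2,2-trifluoroethoxy)phosphoryl]acetate
Conditions: EDC·HCl, DMAP (cat.), CH2Cl2, 0 °C to rt
Reagents that add atoms: none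
Why: Carbodiimide esterification of the Steglich type; only the primary C19 hydroxyl group is acylated, the tertiary C8 hydroxyl group being too hindered. An acyl group without stereochemistry is used so that the slow acylation of a neopentyl alcohol cannot erode any alkene geometry.

Step 15
Reactants: 21 phosphonoacetate; 22 4-[(tert-butyldimethylsilyl)oxy]benzaldehyde
Product: 23 8α-hydroxylabda-13(16),14-dien-19-yl (Z)-3-{4-[(tert-butyldimethylsilyl)oxy]phenyl}prop-2-enoate
Conditions: KN(SiMe3)2 (1 equiv), 18-crown-6, THF, −78 °C
Reagents that add atoms: none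
Why: Still–Gennari olefination: the electron-poor bis(trifluoroethyl) phosphonate makes elimination from the kinetically formed adduct fast, which gives the Z-enoate with aromatic aldehydes. One equivalent of base deprotonates the phosphonate and not the tertiary alcohol.

Step 16
Reactants: 23 silyl-protected Z-coumarate
Product: 24 8α-hydroxylabda-13(16),14-dien-19-yl (Z)-3-(4-hydroxyphenyl)prop-2-enoate (CNP0197278.1)
Conditions: HF·pyridine, pyridine, THF, 0 °C, exclusion of light
Reagents that add atoms: none
Why: Buffered fluoride cleaves the aryl silyl ether under nearly neutral conditions in the dark, so that the Z-enoate is not isomerized; the tertiary alcohol, the ester and the diene do not react.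

## Compound list

1 | (E)-geranylacetone, (5E)-6,10-dimethylundeca-5,9-dien-2-one | CC(=O)CC/C=C(\C)CCC=C(C)C | starting material
2 | 2-[(3E)-4,8-dimethylnona-3,7-dien-1-yl]-2-methyl-1,3-dioxolane | CC1(CC/C=C(\C)CCC=C(C)C)OCCO1 | intermediate
3 | (2E,6E)-2,6-dimethyl-9-(2-methyl-1,3-dioxolan-2-yl)nona-2,6-dien-1-ol | CC1(CC/C=C(\C)CC/C=C(\C)CO)OCCO1 | intermediate
4 | 2-[(3E,7E)-9-bromo-4,8-dimethylnona-3,7-dien-1-yl]-2-methyl-1,3-dioxolane | CC1(CC/C=C(\C)CC/C=C(\C)CBr)OCCO1 | intermediate
5 | (−)-8-phenylmenthol, (1R,2S,5R)-5-methyl-2-(2-phenylpropan-2-yl)cyclohexan-1-ol | O[C@@H]1C[C@H](C)CC[C@H]1C(C)(C)c1ccccc1 | starting material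
6 | ethyl 2-methyl-3-oxobutanoate | CCOC(=O)C(C)C(C)=O | starting material
7 | (1R,2S,5R)-8-phenylmenthyl 2-methyl-3-oxobutanoate (epimers at C2 of the butanoate) | CC(=O)C(C)C(=O)O[C@@H]1C[C@H](C)CC[C@H]1C(C)(C)c1ccccc1 | intermediate
8 | (1R,2S,5R)-8-phenylmenthyl (6E,10E)-2,6,10-trimethyl-13-(2-methyl-1,3-dioxolan-2-yl)-3-oxotrideca-6,10-dienoate | CC1(CC/C=C(\C)CC/C=C(\C)CCC(=O)C(C)C(=O)O[C@@H]2C[C@H](C)CC[C@H]2C(C)(C)c2ccccc2)OCCO1 | intermediate
9 | (1R,2S,5R)-8-phenylmenthyl 13,13-(ethylenedioxy)-3-oxo-14,15-dinorlabd-8(17)-en-19-oate | CC1(CC[C@@H]2[C@@]3(C)CCC(=O)[C@](C)(C(=O)O[C@@H]4C[C@H](C)CC[C@H]4C(C)(C)c4ccccc4)[C@@H]3CCC2=C)OCCO1 | intermediate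
10 | (1R,2S,5R)-8-phenylmenthyl 8α,17-epoxy-13,13-(ethylenedioxy)-3-oxo-14,15-dinorlabdan-19-oate | CC1(CC[C@@H]2[C@@]3(C)CCC(=O)[C@](C)(C(=O)O[C@@H]4C[C@H](C)CC[C@H]4C(C)(C)c4ccccc4)[C@@H]3CC[C@]25CO5)OCCO1 | intermediate
11 | 13,13-(ethylenedioxy)-14,15-dinorlabdane-3β,8α,19-triol (not isolated) | CC1(CC[C@@H]2[C@@]3(C)CC[C@H](O)[C@](C)(CO)[C@@H]3CC[C@@]2(C)O)OCCO1 | intermediate
12 | 3β,8α,19-trihydroxy-14,15-dinorlabdan-13-one | CC(=O)CC[C@@H]1[C@@]2(C)CC[C@H](O)[C@](C)(CO)[C@@H]2CC[C@@]1(C)O | intermediate
13 | 8α-hydroxy-3β,19-(thiocarbonyldioxy)-14,15-dinorlabdan-13-one | CC(=O)CC[C@@H]1[C@@]2(C)CC[C@@H]3OC(=S)OC[C@]3(C)[C@@H]2CC[C@@]1(C)O | intermediate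
14 | O-(8α-hydroxy-13-oxo-14,15-dinorlabdan-19-yl) S-(tributylstannyl) thiocarbonate (not isolated) | CC(=O)CC[C@@H]1[C@@]2(C)CCC[C@](C)(COC(=O)S[Sn](CCCC)(CCCC)CCCC)[C@@H]2CC[C@@]1(C)O | intermediate
15 | 8α,19-dihydroxy-14,15-dinorlabdan-13-one | CC(=O)CC[C@@H]1[C@@]2(C)CCC[C@](C)(CO)[C@@H]2CC[C@@]1(C)O | intermediate
16 | 8α,19-bis(trimethylsilyloxy)-14,15-dinorlabdan-13-one | CC(=O)CC[C@@H]1[C@@]2(C)CCC[C@](C)(CO[Si](C)(C)C)[C@@H]2CC[C@@]1(C)O[Si](C)(C)C | intermediate
17 | 8α,19-bis(trimethylsilyloxy)-14,15-dinorlabd-13(16)-en-13-yl trifluoromethanesulfonate | C=C(OS(=O)(=O)C(F)(F)F)CC[C@@H]1[C@@]2(C)CCC[C@](C)(CO[Si](C)(C)C)[C@@H]2CC[C@@]1(C)O[Si](C)(C)C | intermediate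
18 | 8α,19-bis(trimethylsilyloxy)labda-13(16),14-diene (not isolated) | C=CC(=C)CC[C@@H]1[C@@]2(C)CCC[C@](C)(CO[Si](C)(C)C)[C@@H]2CC[C@@]1(C)O[Si](C)(C)C | intermediate
19 | labda-13(16),14-diene-8α,19-diol | C=CC(=C)CC[C@@H]1[C@@]2(C)CCC[C@](C)(CO)[C@@H]2CC[C@@]1(C)O | intermediate
20 | 2-[bis(2,2,2-trifluoroethoxy)phosphoryl]acetic acid | OC(=O)CP(=O)(OCC(F)(F)F)OCC(F)(F)F | starting material
21 | 8α-hydroxylabda-13(16),14-dien-19-yl 2-[bis(2,2,2-trifluoroethoxy)phosphoryl]acetate | C=CC(=C)CC[C@@H]1[C@@]2(C)CCC[C@](C)(COC(=O)CP(=O)(OCC(F)(F)F)OCC(F)(F)F)[C@@H]2CC[C@@]1(C)O | intermediate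
22 | 4-[(tert-butyldimethylsilyl)oxy]benzaldehyde | O=Cc1ccc(O[Si](C)(C)C(C)(C)C)cc1 | starting material
23 | 8α-hydroxylabda-13(16),14-dien-19-yl (Z)-3-{4-[(tert-butyldimethylsilyl)oxy]phenyl}prop-2-enoate | C=CC(=C)CC[C@@H]1[C@@]2(C)CCC[C@](C)(COC(=O)/C=C\c3ccc(O[Si](C)(C)C(C)(C)C)cc3)[C@@H]2CC[C@@]1(C)O | intermediate
24 | 8α-hydroxylabda-13(16),14-dien-19-yl (Z)-3-(4-hydroxyphenyl)prop-2-enoate, CNP0197278.1 | C=CC(=C)CC[C@@H]1[C@@]2(C)CCC[C@](C)(COC(=O)/C=C\c3ccc(O)cc3)[C@@H]2CC[C@@]1(C)O | target

## Step count and least certain steps

Total step count: 16. Longest linear sequence: 15 steps (from 1 through steps 1–3 and 5–16); step 4 is a one-step branch.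

**Step 6 (key step).** What may go wrong: incomplete shielding of one face of the C4 radical by the auxiliary (or shielding in the opposite sense, see Remark 1), and oxidation of the tertiary C10 radical by divalent copper before the second ring closes, which would stop the cascade after ring A. Fallback (sets out from 3, returns at 12): the alcohol 3 is oxidized with MnO2 to the enal F1 and methylenated (Wittig, Ph3P=CH2) to the triene F2. Hydroboration of the terminal vinyl group with 9-BBN-H gives the primary borane F3, which is coupled in the same flask (Suzuki–Miyaura, PdCl2(dppf), K3PO4) with (Z)-3-iodo-2-methylprop-2-en-1-ol to the (2Z)-allylic alcohol F4. Mild acid removes the ketal to give the hydroxy ketone F5, Sharpless epoxidation (Ti(OiPr)4, D-(−)-diethyl tartrate, t-BuOOH) gives the epoxy alcohol F6, and MeAlCl2 at −78 °C triggers a cation–olefin cyclization terminated by the ketone oxygen, to give the tricyclic enol ether diol F7. Aqueous HCl opens F7 to 12. In this path the absolute configuration comes from the epoxide, C4 from the Z alkene, and C8 is set in the cyclization. Its own weakness, slow ionization of the epoxide next to the CH2O group, is why it is the fallback and not the route.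

**Step 7.** What may go wrong: poor facial selectivity of the epoxidation, with some attack on the β-face leading to the C8 epimer after reduction. Fallback (sets out from 9, returns at 12): dihydroxylation of 9 with OsO4 (cat.) and N-methylmorpholine N-oxide, a bulkier reagent that should discriminate the faces more strongly, gives the 8α,17-diol F8. The primary hydroxyl group is converted into the tosylate F9 (TsCl, pyridine). The LiAlH4/aqueous HCl treatment of step 8 then replaces the tosylate by hydride (directly or through 10, which the C8 alkoxide forms in the flask) and delivers 12.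

**Step 10.** What may go wrong: fragmentation of the radical adduct toward the primary C19–O bond, or a sluggish chain with the hindered cyclic thionocarbonate, leading to partial reduction without loss of the C3 oxygen. Fallback (sets out from 12, returns at 15): the two hydroxyl groups are told apart before the radical step. The primary C19 hydroxyl group is silylated (TBSCl, imidazole) to the silyl ether F10, and the C3 hydroxyl group is converted into the imidazolyl thiocarbonate F11 (1,1'-thiocarbonyldiimidazole, DMAP). Barton–McCombie reduction (Bu3SnH, AIBN) gives the 3-deoxy silyl ether F12, and fluoride (Bu4NF) frees 15.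

**Step 12.** What may go wrong: enolization toward C12 instead of C16, giving the regioisomeric internal triflate, or loss of a silyl ether under the basic conditions. Fallback (sets out from 15, returns at 19): 15 is condensed with 2,4,6-triisopropylbenzenesulfonyl hydrazide to the hydrazone F13. Shapiro reaction (excess n-BuLi, THF, −78 to 0 °C), in which deprotonation occurs at the methyl group, gives the C13 alkenyllithium, which iodine quenches to the alkenyl iodide F14. Stille coupling of F14 with tributyl(vinyl)stannane (Pd(PPh3)4) gives 19 without any silyl protection.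

**Step 15 (with step 16).** What may go wrong: incomplete Z-selectivity in the olefination and Z to E isomerization of the coumarate during desilylation. Fallback (sets out from 19, returns at 24): 19 is acylated at C19 with (Z)-3-iodoacrylic acid (carbodiimide, DMAP) to the (Z)-3-iodoacrylate F15. A stereoretentive Suzuki–Miyaura coupling with 4-hydroxyphenylboronic acid (Pd(PPh3)4, K3PO4, THF/H2O, rt, dark) forms the aryl–alkene bond and gives 24 directly, with no silyl ether to remove.

## Further compounds

F1 | step 6 | (2E,6E)-2,6-dimethyl-9-(2-methyl-1,3-dioxolan-2-yl)nona-2,6-dienal | CC1(CC/C=C(\C)CC/C=C(\C)C=O)OCCO1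
F2 | step 6 | 2-[(3E,7E)-4,8-dimethyldeca-3,7,9-trien-1-yl]-2-methyl-1,3-dioxolane | CC1(CC/C=C(\C)CC/C=C(\C)C=C)OCCO1
F3 | step 6 | 9-[(3E,7E)-3,7-dimethyl-10-(2-methyl-1,3-dioxolan-2-yl)deca-3,7-dien-1-yl]-9-borabicyclo[3.3.1]nonane | CC1(CC/C=C(\C)CC/C=C(\C)CCB2C3CCCC2CCC3)OCCO1
F4 | step 6 | (2Z,6E,10E)-2,6,10-trimethyl-13-(2-methyl-1,3-dioxolan-2-yl)trideca-2,6,10-trien-1-ol | CC1(CC/C=C(\C)CC/C=C(\C)CC/C=C(/C)CO)OCCO1
F5 | step 6 | (5E,9E,13Z)-15-hydroxy-6,10,14-trimethylpentadeca-5,9,13-trien-2-one | CC(=O)CC/C=C(\C)CC/C=C(\C)CC/C=C(/C)CO
F6 | step 6 | (5E,9E)-12-[(2S,3R)-3-(hydroxymethyl)-3-methyloxiran-2-yl]-6,10-dimethyldodeca-5,9-dien-2-one | CC(=O)CC/C=C(\C)CC/C=C(\C)CC[C@@H]1O[C@]1(C)CO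
F7 | step 6 | 8α,13-epoxy-14,15-dinorlabd-12-ene-3β,19-diol | CC1=CC[C@@H]2[C@@]3(C)CC[C@H](O)[C@](C)(CO)[C@@H]3CC[C@@]2(C)O1
F8 | step 7 | (1R,2S,5R)-8-phenylmenthyl 13,13-(ethylenedioxy)-8α,17-dihydroxy-3-oxo-14,15-dinorlabdan-19-oate | CC1(CC[C@@H]2[C@@]3(C)CCC(=O)[C@](C)(C(=O)O[C@@H]4C[C@H](C)CC[C@H]4C(C)(C)c4ccccc4)[C@@H]3CC[C@@]2(CO)O)OCCO1
F9 | step 7 | (1R,2S,5R)-8-phenylmenthyl 13,13-(ethylenedioxy)-8α-hydroxy-3-oxo-17-(tosyloxy)-14,15-dinorlabdan-19-oate | CC1(CC[C@@H]2[C@@]3(C)CCC(=O)[C@](C)(C(=O)O[C@@H]4C[C@H](C)CC[C@H]4C(C)(C)c4ccccc4)[C@@H]3CC[C@@]2(COS(=O)(=O)c4ccc(C)cc4)O)OCCO1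
F10 | step 10 | 19-[(tert-butyldimethylsilyl)oxy]-3β,8α-dihydroxy-14,15-dinorlabdan-13-one | CC(=O)CC[C@@H]1[C@@]2(C)CC[C@H](O)[C@](C)(CO[Si](C)(C)C(C)(C)C)[C@@H]2CC[C@@]1(C)O
F11 | step 10 | O-{19-[(tert-butyldimethylsilyl)oxy]-8α-hydroxy-13-oxo-14,15-dinorlabdan-3β-yl} 1H-imidazole-1-carbothioate | CC(=O)CC[C@@H]1[C@@]2(C)CC[C@H](OC(=S)n3ccnc3)[C@](C)(CO[Si](C)(C)C(C)(C)C)[C@@H]2CC[C@@]1(C)O
F12 | step 10 | 19-[(tert-butyldimethylsilyl)oxy]-8α-hydroxy-14,15-dinorlabdan-13-one | CC(=O)CC[C@@H]1[C@@]2(C)CCC[C@](C)(CO[Si](C)(C)C(C)(C)C)[C@@H]2CC[C@@]1(C)O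
F13 | step 12 | 8α,19-dihydroxy-14,15-dinorlabdan-13-one 2,4,6-triisopropylbenzenesulfonylhydrazone | CC(CC[C@@H]1[C@@]2(C)CCC[C@](C)(CO)[C@@H]2CC[C@@]1(C)O)=NNS(=O)(=O)c1c(C(C)C)cc(C(C)C)cc1C(C)C
F14 | step 12 | 13-iodo-14,15-dinorlabd-13(16)-ene-8α,19-diol | C=C(I)CC[C@@H]1[C@@]2(C)CCC[C@](C)(CO)[C@@H]2CC[C@@]1(C)O
F15 | step 15 | 8α-hydroxylabda-13(16),14-dien-19-yl (Z)-3-iodoprop-2-enoate | C=CC(=C)CC[C@@H]1[C@@]2(C)CCC[C@](C)(COC(=O)/C=C\I)[C@@H]2CC[C@@]1(C)O
A1 | alternative 1 | (S)-Wieland–Miescher ketone | C[C@]12CCC(=O)C=C1CCCC2=O
A2 | alternative 1 | methyl 4α,10β-dimethyl-3-oxo-9,9-(ethylenedioxy)-5α-decalin-4β-carboxylate (ring atoms in labdane numbering) | C12(OCCO1)[C@@]3(C)CCC(=O)[C@](C)(C(=O)OC)[C@@H]3CCC2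
A3 | alternative 2 | (5E,9E)-14-{[(tert-butyldimethylsilyl)oxy]methyl}-6,10-dimethylpentadeca-5,9,14-trien-2-one | CC(=O)CC/C=C(\C)CC/C=C(\C)CCCC(=C)CO[Si](C)(C)C(C)(C)C
A4 | alternative 2 | 19-[(tert-butyldimethylsilyl)oxy]-8α,13-epoxy-14,15-dinorlabd-12-ene | CC1=CC[C@@H]2[C@@]3(C)CCC[C@](C)(CO[Si](C)(C)C(C)(C)C)[C@@H]3CC[C@@]2(C)O1
A5 | alternative 3 | (+)-sclareolide | O=C1C[C@@H]2[C@@]3(C)CCCC(C)(C)[C@@H]3CC[C@@]2(C)O1
A6 | alternative 3 | 19-hydroxysclareolide | O=C1C[C@@H]2[C@@]3(C)CCC[C@](C)(CO)[C@@H]3CC[C@@]2(C)O1
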